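**Retrosynthetic overview**
- Target 17 ⇐ diol 13: acetate on the tertiary O-4 last, angelate on the secondary O-3 before it.
- Ring A is closed last through the C3–C4 bond: the aldehyde carbon of keto-aldehyde 11 acts as an acyl anion (carbene catalysis) and adds to the acetyl ketone; the ketol is reduced in the same flask.
- 11 ⇐ ozonolysis of diene ketone 10 (butenyl → C1–C3 propanal arm; isopropenyl → C4/C15 acetyl); the isopropyl group comes from alkylation of the enolate released from enol acetate 7.
- Ring B (with C5 and C10 fixed) ⇐ cyclobutane cleavage of pinane ketone 6; quaternary C10 by methyl 1,4-addition anti to the gem-dimethyl bridge of enone 5.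
- 5 ⇐ (−)-verbenone 1 by α-allylation then Cope rearrangement (net γ-allylation). Ring order: ring B from the chiral pool, then ring A.

Assumption: the stereo-SMILES is taken literally, i.e. the cis-fused eudesmane (H-5 and CH3-14 both β) with 3α-angelate, 4α-acetate and 7β-isopropyl. Eudesmane numbering (C-1 to C-15) is used for positions.
Assumption: the (5aS,10bR) antipode of the triazolium salt in step 7 is taken as the one that delivers the 4α-alcohol; if the sense is opposite, its mirror image is used and nothing else changes.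

Step 1
Reactants: 1 (1S,5S)-4,6,6-trimethylbicyclo[3.1.1]hept-3-en-2-one [(−)-verbenone]; 2 allyl bromide
Product: 4 (1S,3R,5R)-6,6-dimethyl-4-methylidene-3-(prop-2-en-1-yl)bicyclo[3.1.1]heptan-2-one, via lithium dienolate 3 (not isolated)
Conditions: LDA, THF, −78 °C; 2, −78 → −30 °C; aq. NH4Cl at −30 °C
Reagents that add atoms: none
Why: Kinetic enolate alkylation of the linear lithium dienolate (only the C-4 methyl can be deprotonated) takes place at the α-carbon, anti to the gem-dimethyl bridge, giving the deconjugated α-allyl ketone that is a 1,5-diene.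

Step 2
Reactants: 4 (1S,3R,5R)-6,6-dimethyl-4-methylidene-3-(prop-2-en-1-yl)bicyclo[3.1.1]heptan-2-one
Product: 5 (1S,5R)-4-(but-3-en-1-yl)-6,6-dimethylbicyclo[3.1.1]hept-3-en-2-one
Conditions: toluene, BHT (cat.), 160 °C, sealed tube
Reagents that add atoms: none
Why: Cope [3,3]-sigmatropic rearrangement moves the allyl terminus onto the exocyclic methylene carbon and restores the conjugated enone (net γ-allylation), so the old methyl carbon becomes C-1 of a butenyl arm and no stereocentre is created.

Step 3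
Reactants: 5 (1S,5R)-4-(but-3-en-1-yl)-6,6-dimethylbicyclo[3.1.1]hept-3-en-2-one
Product: 6 (1S,4R,5S)-4-(but-3-en-1-yl)-4,6,6-trimethylbicyclo[3.1.1]heptan-2-one
Conditions: MeMgBr, CuBr·SMe2 (10 mol %), THF, −30 → 0 °C; aq. NH4Cl
Reagents that add atoms: methylmagnesium bromide, C[Mg]Br
Why: Copper-catalysed conjugate addition delivers methyl from the face anti to the gem-dimethyl bridge, which sets the quaternary carbon (future C-10, R) with the butenyl arm cis to the bridge carbon that becomes C-4, as the cis ring fusion requires.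

Step 4
Reactants: 6 (1S,4R,5S)-4-(but-3-en-1-yl)-4,6,6-trimethylbicyclo[3.1.1]heptan-2-one
Product: 7 (4R,5R)-5-(but-3-en-1-yl)-5-methyl-4-(prop-1-en-2-yl)cyclohex-1-en-1-yl acetate
Conditions: BF3·OEt2, Zn(OAc)2, Ac2O, rt
Reagents that add atoms: acetic anhydride, CC(=O)OC(C)=O
Why: Lewis-acid cyclobutane fragmentation (retro-aldol-type cleavage of the bond between the ketone α-carbon and the gem-dimethyl carbon) gives the enol acetate and, after proton loss from the tertiary cation, the isopropenyl group; the bonds to future C-5 and C-10 are untouched, so both keep their configuration.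

Step 5
Reactants: 7 (4R,5R)-5-(but-3-en-1-yl)-5-methyl-4-(prop-1-en-2-yl)cyclohex-1-en-1-yl acetate; 8 2-iodopropane
Product: 10 (2R,4R,5R)-5-(but-3-en-1-yl)-5-methyl-2-(propan-2-yl)-4-(prop-1-en-2-yl)cyclohexan-1-one, via lithium enolate 9 (not isolated)
Conditions: MeLi (2.1 equiv), THF, 0 °C; then DMPU, 8 (5 equiv), −20 °C → rt
Reagents that add atoms: none
Why: MeLi cleaves the enol acetate to the regiodefined lithium enolate, and SN2 enolate alkylation (slow with a secondary iodide) occurs by axial attack on the half-chair with the isopropenyl group equatorial, placing isopropyl trans to it (7β).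

Step 6
Reactants: 10 (2R,4R,5R)-5-(but-3-en-1-yl)-5-methyl-2-(propan-2-yl)-4-(prop-1-en-2-yl)cyclohexan-1-one
Product: 11 3-[(1R,2S,4R)-2-acetyl-1-methyl-5-oxo-4-(propan-2-yl)cyclohexyl]propanal
Conditions: O3, CH2Cl2, −78 °C; then Me2S, −78 °C → rt
Reagents that add atoms: ozone, [O-][O+]=O
Why: Ozonolysis with reductive work-up cleaves both 1-alkenes (butenyl → propanal arm C-1 to C-3, isopropenyl → acetyl C-4/C-15) under neutral conditions that leave the epimerisable centres C-5 and C-7 untouched.

Step 7 (key step)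
Reactants: 11 3-[(1R,2S,4R)-2-acetyl-1-methyl-5-oxo-4-(propan-2-yl)cyclohexyl]propanal
Product: 13 (3R,4aS,5S,6R,8aR)-5,6-dihydroxy-5,8a-dimethyl-3-(propan-2-yl)octahydronaphthalen-2(1H)-one, via ketol 12 (not isolated)
Conditions: (5aS,10bR)-2-(pentafluorophenyl)-5a,10b-dihydro-4H,6H-indeno[2,1-b][1,2,4]triazolo[4,3-d][1,4]oxazin-2-ium tetrafluoroborate C18H11BF9N3O (15 mol %), i-Pr2NEt (15 mol %), toluene (0.02 M), rt; then MeOH, NaBH4, −78 °C
Reagents that add atoms: none
Why: In an intramolecular crossed aldehyde–ketone benzoin reaction the carbene-bound aldehyde carbon (Breslow intermediate, an acyl anion) adds to the acetyl carbonyl and closes ring A as the cis-decalin; because the two chair-like closures are close in energy, the chiral triazolium selects the ketone face to give the 4α tertiary alcohol, and NaBH4 then attacks the C-3 ketone axially from the open β face, anti to the axial C4–O bond, to give the 3α (equatorial) alcohol cis to 4-OH.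

Step 8
Reactants: 13 (3R,4aS,5S,6R,8aR)-5,6-dihydroxy-5,8a-dimethyl-3-(propan-2-yl)octahydronaphthalen-2(1H)-one; 14 angelic acid [(2Z)-2-methylbut-2-enoic acid]
Product: 16 (1S,2R,4aR,7R,8aS)-1-hydroxy-1,4a-dimethyl-6-oxo-7-(propan-2-yl)decahydronaphthalen-2-yl (2Z)-2-methylbut-2-enoate, via mixed anhydride 15 (not isolated)
Conditions: 14, 2,4,6-trichlorobenzoyl chloride, Et3N, toluene, rt, 2 h; then 13, 80 °C
Reagents that add atoms: 2,4,6-trichlorobenzoyl chloride, O=C(Cl)c1c(Cl)cc(Cl)cc1Cl (its acyl group is carried by intermediate 15 only)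
Why: Yamaguchi-type esterification through the preformed mixed anhydride, without a nucleophilic catalyst that could isomerise the Z-alkene to the tiglate, acylates only the equatorial secondary 3-OH because the axial tertiary 4-OH is inert.

Step 9
Reactants: 16 (1S,2R,4aR,7R,8aS)-1-hydroxy-1,4a-dimethyl-6-oxo-7-(propan-2-yl)decahydronaphthalen-2-yl (2Z)-2-methylbut-2-enoate
Product: 17 (1S,2R,4aR,7R,8aS)-1-(acetyloxy)-1,4a-dimethyl-6-oxo-7-(propan-2-yl)decahydronaphthalen-2-yl (2Z)-2-methylbut-2-enoate
Conditions: Ac2O, Sc(OTf)3 (3 mol %), MeCN, −20 °C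
Reagents that add atoms: acetic anhydride, CC(=O)OC(C)=O
Why: Lewis-acid-catalysed acetylation with Ac2O acylates hindered tertiary alcohols at low temperature with retention at C-4 and without touching the angelate; the 7β-isopropyl group is the thermodynamic epimer of the finished cis-decalin, so no centre is scrambled.

**Compound list**
1 | (1S,5S)-4,6,6-trimethylbicyclo[3.1.1]hept-3-en-2-one [(−)-verbenone] | CC1=CC(=O)[C@H]2C[C@@H]1C2(C)C | starting material
2 | allyl bromide (3-bromoprop-1-ene) | C=CCBr | starting material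
3 | lithium (1S,5R)-6,6-dimethyl-4-methylidenebicyclo[3.1.1]hept-2-en-2-olate | [Li+].[O-]C1=CC(=C)[C@@H]2C[C@H]1C2(C)C | intermediate
4 | (1S,3R,5R)-6,6-dimethyl-4-methylidene-3-(prop-2-en-1-yl)bicyclo[3.1.1]heptan-2-one (allyl anti to the gem-dimethyl bridge) | C=CC[C@H]1C(=O)[C@H]2C[C@@H](C1=C)C2(C)C | intermediate
5 | (1S,5R)-4-(but-3-en-1-yl)-6,6-dimethylbicyclo[3.1.1]hept-3-en-2-one | C=CCCC1=CC(=O)[C@H]2C[C@@H]1C2(C)C | intermediate
6 | (1S,4R,5S)-4-(but-3-en-1-yl)-4,6,6-trimethylbicyclo[3.1.1]heptan-2-one (new methyl anti to the bridge) | C=CCC[C@]1(C)CC(=O)[C@H]2C[C@@H]1C2(C)C | intermediate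
7 | (4R,5R)-5-(but-3-en-1-yl)-5-methyl-4-(prop-1-en-2-yl)cyclohex-1-en-1-yl acetate (butenyl cis to isopropenyl) | CC(=O)OC1=CC[C@H](C(C)=C)[C@](C)(CCC=C)C1 | intermediate
8 | 2-iodopropane | CC(C)I | starting material
9 | lithium (4R,5R)-5-(but-3-en-1-yl)-5-methyl-4-(prop-1-en-2-yl)cyclohex-1-en-1-olate | [Li+].[O-]C1=CC[C@H](C(C)=C)[C@](C)(CCC=C)C1 | intermediate
10 | (2R,4R,5R)-5-(but-3-en-1-yl)-5-methyl-2-(propan-2-yl)-4-(prop-1-en-2-yl)cyclohexan-1-one (isopropyl trans to isopropenyl) | C=CCC[C@]1(C)CC(=O)[C@@H](C(C)C)C[C@@H]1C(C)=C | intermediate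
11 | 3-[(1R,2S,4R)-2-acetyl-1-methyl-5-oxo-4-(propan-2-yl)cyclohexyl]propanal | O=CCC[C@]1(C)CC(=O)[C@@H](C(C)C)C[C@@H]1C(C)=O | intermediate
12 | (1S,4aR,7R,8aS)-1-hydroxy-1,4a-dimethyl-7-(propan-2-yl)octahydronaphthalene-2,6(1H,3H)-dione (cis-fused; 4α-OH in eudesmane numbering) | O=C1CC[C@]2(C)CC(=O)[C@@H](C(C)C)C[C@@H]2[C@]1(C)O | intermediate
13 | (3R,4aS,5S,6R,8aR)-5,6-dihydroxy-5,8a-dimethyl-3-(propan-2-yl)octahydronaphthalen-2(1H)-one (3α,4α-diol) | O[C@@H]1CC[C@]2(C)CC(=O)[C@@H](C(C)C)C[C@@H]2[C@]1(C)O | intermediate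
14 | angelic acid [(2Z)-2-methylbut-2-enoic acid] | C/C=C(/C)C(=O)O | starting material
15 | (2Z)-2-methylbut-2-enoic 2,4,6-trichlorobenzoic anhydride | C/C=C(/C)C(=O)OC(=O)c1c(Cl)cc(Cl)cc1Cl | intermediate
16 | (1S,2R,4aR,7R,8aS)-1-hydroxy-1,4a-dimethyl-6-oxo-7-(propan-2-yl)decahydronaphthalen-2-yl (2Z)-2-methylbut-2-enoate | C/C=C(/C)C(=O)O[C@@H]1CC[C@]2(C)CC(=O)[C@@H](C(C)C)C[C@@H]2[C@]1(C)O | intermediate
17 | (1S,2R,4aR,7R,8aS)-1-(acetyloxy)-1,4a-dimethyl-6-oxo-7-(propan-2-yl)decahydronaphthalen-2-yl (2Z)-2-methylbut-2-enoate | C/C=C(/C)C(=O)O[C@@H]1CC[C@]2(C)CC(=O)[C@@H](C(C)C)C[C@@H]2[C@]1(C)OC(C)=O | target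

**Total step count:** 9. **Longest linear sequence:** 9 steps (1 → 17).

**Three steps most likely to fail**

Step 7. The substrate has three carbonyl groups and base-sensitive α-centres. The sense of the catalyst control at C-4 is predicted, not known, and aldol side reactions or addition to the ring ketone may compete. Fallback: the same keto-aldehyde 11 is closed without base by reductive ketyl–carbonyl (pinacol) coupling with SmI2 (2.5 equiv, THF, t-BuOH, −78 °C). The aldehyde ketyl adds to the acetyl carbonyl bound to the same trivalent samarium centre and gives the cis-3,4-diol directly; any C-4 epimer is separated. This sets out from 11 and comes back to the route at 13, and it makes no new compound.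

Step 5. SN2 alkylation of an enolate with a secondary iodide is slow and competes with elimination, so the yield may be poor. Fallback, setting out from 7: the enolate 9 (MeLi, THF) is trapped with acetone to give the acetone aldol adduct F1. Dehydration (SOCl2, pyridine, then DBU) gives the isopropylidene ketone F2. OsO4 (cat.)/NaIO4/2,6-lutidine cleaves only the two 1-alkenes and leaves the tetrasubstituted enone, giving the keto-aldehyde F3. The carbene cyclisation of step 7 gives the ketol F4 (not isolated), and NaBH4 at −78 °C gives the diol F5. Hydrogenation (H2, Pd/C, EtOAc) followed by K2CO3/MeOH sets C-7 as the thermodynamic 7β epimer, and the route is rejoined at 13.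

Step 2. The deconjugated ketone 4 can slip back into conjugation (trace acid or base) faster than it rearranges, which would block the sigmatropic step. Fallback, setting out from 1: radical bromination of the only available γ-position (NBS, AIBN (azobisisobutyronitrile), PhCF3, reflux) gives the bromomethyl enone F6. Keck radical allylation (allyltributylstannane, AIBN, benzene, 80 °C) then gives 5 directly, where the route is rejoined.

**Further compounds**
F0 | step 7 | none | none
F1 | step 5 | (2R,4R,5R)-5-(but-3-en-1-yl)-2-(2-hydroxypropan-2-yl)-5-methyl-4-(prop-1-en-2-yl)cyclohexan-1-one | C=CCC[C@]1(C)CC(=O)[C@@H](C(C)(C)O)C[C@@H]1C(C)=C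
F2 | step 5 | (4R,5R)-5-(but-3-en-1-yl)-5-methyl-4-(prop-1-en-2-yl)-2-(propan-2-ylidene)cyclohexan-1-one | C=CCC[C@]1(C)CC(=O)C(=C(C)C)C[C@@H]1C(C)=C
F3 | step 5 | 3-[(1R,2S)-2-acetyl-1-methyl-5-oxo-4-(propan-2-ylidene)cyclohexyl]propanal | O=CCC[C@]1(C)CC(=O)C(=C(C)C)C[C@@H]1C(C)=O
F4 | step 5 | (1S,4aR,8aS)-1-hydroxy-1,4a-dimethyl-7-(propan-2-ylidene)octahydronaphthalene-2,6(1H,3H)-dione | O=C1CC[C@]2(C)CC(=O)C(=C(C)C)C[C@@H]2[C@]1(C)O
F5 | step 5 | (4aS,5S,6R,8aR)-5,6-dihydroxy-5,8a-dimethyl-3-(propan-2-ylidene)octahydronaphthalen-2(1H)-one | O[C@@H]1CC[C@]2(C)CC(=O)C(=C(C)C)C[C@@H]2[C@]1(C)O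
F6 | step 2 | (1S,5R)-4-(bromomethyl)-6,6-dimethylbicyclo[3.1.1]hept-3-en-2-one | BrCC1=CC(=O)[C@H]2C[C@@H]1C2(C)C
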